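The route rests on one disconnection: the E-trisubstituted C2′=C3′ olefin of the side chain, lying between the benzylic C1′ on ring A and the C4′ carbinol, is treated as a methyl group and a benzyl group added cis across a terminal alkyne. A single operation, zirconium-catalysed methylalumination followed by palladium-catalysed benzylic coupling, forms the C3′–CH3 and C1′–C2′ bonds and fixes the olefin geometry. Its precursor is the ring-B alkyne, a propargylic silyl ether carrying all four stereocentres with the ketone masked as a dioxolane; the partner is the bis-silylated chloro-orcinol benzyl bromide. Ring B comes from two anti-selective cuprate/enolate alkylations; the hydroxyquinone is unveiled last.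

Key step: step 17

Remark on labels: ring A is the hydroxyquinone (C1 and C4 carbonyls, C2 OH, C3 side chain, C5 Cl, C6 CH3); ring B is the cyclohexanone (C1 quaternary, C2 the methine next to the C3 ketone, C6 the other methyl-bearing carbon); C1′–C5′ run from ring A to ring B.

Remark on configuration: in the target the C6 methyl of ring B is trans to the C1 methyl (cis to the side chain); a Diels–Alder adduct of an (E)-2-methylbut-2-enal would place these methyls cis, so ring B is built by conjugate additions instead.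

Remark on the arene: 2,6-dihydroxy-4-methylbenzaldehyde (atranol) is assumed to be purchasable; starting from it avoids ortho-lithiation of an aryl silyl ether, which invites silyl migration from oxygen to carbon.

**Ring-B fragment**

Step 1
Reactants: 1 propanal; 2 but-3-en-2-one
Product: 3 (2S)-2-methyl-5-oxohexanal
Conditions: (R)-2-(methoxydiphenylmethyl)pyrrolidine (5 mol %), ethyl 3,4-dihydroxybenzoate (20 mol %), neat, 4 °C
Reagents that add atoms: none
Why: Enamine-catalysed asymmetric Michael addition, in which the (R)-diarylprolinol ether shields one face of the (E)-enamine of propanal so that the vinyl ketone should add from the open face and set the (S) centre that becomes C6 of ring B.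

Step 2
Reactants: 3 (2S)-2-methyl-5-oxohexanal
Product: 4 (4S)-4-methylcyclohex-2-en-1-one
Conditions: LiOH, i-PrOH, rt
Reagents that add atoms: none
Why: Intramolecular aldol condensation (the ring-closing half of a Robinson annulation) of the methyl ketone enolate onto the aldehyde, which turns the α-stereocentre of 3 into the less labile γ-carbon of the enone.

Step 3
Reactants: 4 (4S)-4-methylcyclohex-2-en-1-one
Product: 5 trimethyl{[(3R,4S)-4-methyl-3-(prop-2-en-1-yl)cyclohex-1-en-1-yl]oxy}silane
Conditions: allylMgBr, CuBr·SMe2, Me3SiCl, THF, −78 °C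
Reagents that add atoms: allylmagnesium bromide, C=CC[Mg]Br; chlorotrimethylsilane, C[Si](C)(C)Cl
Why: Silyl-chloride-accelerated conjugate addition of an allylcopper reagent favours 1,4- over 1,2-addition and traps the enolate as a regiodefined silyl enol ether; allyl enters anti to the C4 methyl, but this centre is flattened again in the next step.

Step 4
Reactants: 5 trimethyl{[(3R,4S)-4-methyl-3-(prop-2-en-1-yl)cyclohex-1-en-1-yl]oxy}silane
Product: 6 (4S)-4-methyl-3-(prop-2-en-1-yl)cyclohex-2-en-1-one
Conditions: Pd(OAc)2 (10 mol %), O2 (1 atm), DMSO, rt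
Reagents that add atoms: none
Why: Saegusa–Ito oxidation, in which the palladium enolate formed at C2 has only the C3 hydrogen available for β-hydride elimination, so the enone returns with the allyl group on its β-carbon and the C4 centre untouched.

Step 5
Reactants: 6 (4S)-4-methyl-3-(prop-2-en-1-yl)cyclohex-2-en-1-one
Product: 8 (2R,3S,4S)-2,3,4-trimethyl-3-(prop-2-en-1-yl)cyclohexan-1-one, via lithium enolate 7 (not isolated)
Conditions: Me2CuLi (from MeLi, CuI), Et2O, −20 → 0 °C; then MeI (excess), DMPU, THF, 0 °C → rt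
Reagents that add atoms: lithium dimethylcuprate, [Li+].C[Cu-]C; iodomethane, CI
Why: Cuprate conjugate addition followed by enolate C-alkylation: methyl should add to C3 anti to the pseudoaxial C4 methyl (leaving allyl cis to that methyl), and iodomethane should then attack C2 of enolate 7 axially on the face opposite the pseudoaxial allyl group, placing the C2 methyl trans to allyl.

Step 6
Reactants: 8 (2R,3S,4S)-2,3,4-trimethyl-3-(prop-2-en-1-yl)cyclohexan-1-one
Product: 9 (6R,7S,8S)-6,7,8-trimethyl-7-(prop-2-en-1-yl)-1,4-dioxaspiro[4.5]decane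
Conditions: Me3SiOCH2CH2OSiMe3, Me3SiOTf (cat.), CH2Cl2, −78 → −20 °C
Reagents that add atoms: 1,2-bis(trimethylsilyloxy)ethane, C[Si](C)(C)OCCO[Si](C)(C)C
Why: Silyl-triflate-catalysed ketalisation with the bis-silyl ether of ethylene glycol (Noyori conditions) is aprotic and kinetic, so the enolisable C2 centre next to the carbonyl should not epimerise.

Step 7
Reactants: 9 (6R,7S,8S)-6,7,8-trimethyl-7-(prop-2-en-1-yl)-1,4-dioxaspiro[4.5]decane
Product: 10 2-[(6R,7S,8S)-6,7,8-trimethyl-1,4-dioxaspiro[4.5]decan-7-yl]acetaldehyde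
Conditions: O3, CH2Cl2, −78 °C; then PPh3, −78 °C → rt
Reagents that add atoms: ozone, [O-][O+]=O
Why: Ozonolysis with reductive work-up cleaves the only olefin to the aldehyde, and the ketal carbon bears no hydrogen and is inert to ozone.

Step 8
Reactants: 10 2-[(6R,7S,8S)-6,7,8-trimethyl-1,4-dioxaspiro[4.5]decan-7-yl]acetaldehyde; 11 ethynyltrimethylsilane
Product: 13 4-(trimethylsilyl)-1-[(6R,7S,8S)-6,7,8-trimethyl-1,4-dioxaspiro[4.5]decan-7-yl]but-3-yn-2-ol (both carbinol epimers), via lithium acetylide 12 (not isolated)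
Conditions: n-BuLi, THF, −78 °C; then 10; aq. NH4Cl
Reagents that add atoms: none
Why: 1,2-Addition of a lithium acetylide to an aldehyde; the new carbinol centre forms as a mixture that the next oxidation erases.

Step 9
Reactants: 13 4-(trimethylsilyl)-1-[(6R,7S,8S)-6,7,8-trimethyl-1,4-dioxaspiro[4.5]decan-7-yl]but-3-yn-2-ol
Product: 14 4-(trimethylsilyl)-1-[(6R,7S,8S)-6,7,8-trimethyl-1,4-dioxaspiro[4.5]decan-7-yl]but-3-yn-2-one
Conditions: Dess–Martin periodinane, NaHCO3, CH2Cl2, 0 °C → rt
Reagents that add atoms: none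
Why: Dess–Martin oxidation of a propargylic alcohol to the ynone under buffered conditions that spare the ketal.

Step 10
Reactants: 14 4-(trimethylsilyl)-1-[(6R,7S,8S)-6,7,8-trimethyl-1,4-dioxaspiro[4.5]decan-7-yl]but-3-yn-2-one
Product: 15 (2S)-4-(trimethylsilyl)-1-[(6R,7S,8S)-6,7,8-trimethyl-1,4-dioxaspiro[4.5]decan-7-yl]but-3-yn-2-ol
Conditions: Ru[(S,S)-TsDPEN](p-cymene) (2 mol %), i-PrOH, rt
Reagents that add atoms: none
Why: Noyori asymmetric transfer hydrogenation of an alkynyl ketone, in which the (S,S)-diamine ligand directs hydride delivery so that the (S) carbinol at C4′ should result under catalyst control, the ring stereocentres being too remote to interfere.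

Step 11
Reactants: 15 (2S)-4-(trimethylsilyl)-1-[(6R,7S,8S)-6,7,8-trimethyl-1,4-dioxaspiro[4.5]decan-7-yl]but-3-yn-2-ol
Product: 16 (2S)-1-[(6R,7S,8S)-6,7,8-trimethyl-1,4-dioxaspiro[4.5]decan-7-yl]but-3-yn-2-ol
Conditions: K2CO3 (cat.), MeOH, rt
Reagents that add atoms: none
Why: Base-catalysed methanolysis of the alkynyl C–Si bond (protodesilylation) frees the terminal alkyne without touching the carbinol or the ketal.

Step 12
Reactants: 16 (2S)-1-[(6R,7S,8S)-6,7,8-trimethyl-1,4-dioxaspiro[4.5]decan-7-yl]but-3-yn-2-ol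
Product: 17 tert-butyl(dimethyl){[(2S)-1-[(6R,7S,8S)-6,7,8-trimethyl-1,4-dioxaspiro[4.5]decan-7-yl]but-3-yn-2-yl]oxy}silane
Conditions: t-BuMe2SiCl, imidazole, DMF, rt
Reagents that add atoms: tert-butyldimethylsilyl chloride, CC(C)(C)[Si](C)(C)Cl
Why: Imidazole-promoted silylation of a secondary alcohol gives the ether that tolerates the organoaluminium and palladium chemistry of the key step.

**Ring-A fragment**

Step 13
Reactants: 18 2,6-dihydroxy-4-methylbenzaldehyde
Product: 19 3-chloro-2,6-dihydroxy-4-methylbenzaldehyde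
Conditions: SO2Cl2 (1.0 equiv), Et2O, 0 °C
Reagents that add atoms: sulfuryl chloride, ClS(Cl)(=O)=O
Why: Electrophilic aromatic chlorination; the two free ring positions are equivalent and activated by the hydroxyl groups, and one equivalent of reagent should stop at the monochloride.

Step 14
Reactants: 19 3-chloro-2,6-dihydroxy-4-methylbenzaldehyde
Product: 20 2,6-bis[(tert-butyldimethylsilyl)oxy]-3-chloro-4-methylbenzaldehyde
Conditions: t-BuMe2SiOTf, 2,6-lutidine, CH2Cl2, 0 °C
Reagents that add atoms: tert-butyldimethylsilyl trifluoromethanesulfonate, CC(C)(C)[Si](C)(C)OS(=O)(=O)C(F)(F)F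
Why: Silylation with the silyl triflate and a hindered pyridine base overcomes the hydrogen bonding of both phenols to the formyl group.

Step 15
Reactants: 20 2,6-bis[(tert-butyldimethylsilyl)oxy]-3-chloro-4-methylbenzaldehyde
Product: 21 {2,6-bis[(tert-butyldimethylsilyl)oxy]-3-chloro-4-methylphenyl}methanol
Conditions: i-Bu2AlH, CH2Cl2, −78 °C; Rochelle-salt work-up
Reagents that add atoms: none
Why: Aluminium hydride reduction of the aldehyde in an aprotic solvent at low temperature, which avoids alkoxide-driven migration of a phenolic silyl group to the benzylic oxygen.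

Step 16
Reactants: 21 {2,6-bis[(tert-butyldimethylsilyl)oxy]-3-chloro-4-methylphenyl}methanol
Product: 22 2-(bromomethyl)-1,3-bis[(tert-butyldimethylsilyl)oxy]-4-chloro-5-methylbenzene
Conditions: CBr4, PPh3, CH2Cl2, 0 °C; used at once
Reagents that add atoms: carbon tetrabromide, BrC(Br)(Br)Br
Why: Appel bromination converts the benzylic alcohol to the bromide under neutral conditions that leave the aryl silyl ethers in place.

**Key step and end game**

Step 17
Reactants: 17 tert-butyl(dimethyl){[(2S)-1-[(6R,7S,8S)-6,7,8-trimethyl-1,4-dioxaspiro[4.5]decan-7-yl]but-3-yn-2-yl]oxy}silane; 22 2-(bromomethyl)-1,3-bis[(tert-butyldimethylsilyl)oxy]-4-chloro-5-methylbenzene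
Product: 24 fully silylated coupling product, 2-{(2E,4S)-4-[(tert-butyldimethylsilyl)oxy]-3-methyl-5-[(6R,7S,8S)-6,7,8-trimethyl-1,4-dioxaspiro[4.5]decan-7-yl]pent-2-en-1-yl}-1,3-bis[(tert-butyldimethylsilyl)oxy]-4-chloro-5-methylbenzene, via alkenylalane 23 (not isolated)
Conditions: Me3Al (3 equiv), Cp2ZrCl2 (0.25 equiv), H2O (1.5 equiv), CH2Cl2, −30 → 0 °C; volatiles removed in vacuo; then 22, Pd(PPh3)4 (5 mol %), THF, rt
Reagents that add atoms: trimethylaluminium, C[Al](C)C
Why: Cp2ZrCl2 and Me3Al form a methylzirconium–aluminium species that adds methyl and metal syn across the terminal alkyne of 17, methyl to the internal carbon C3′ and metal to C2′, and exchange with aluminium leaves the (E)-alkenyldimethylalane 23. Zerovalent palladium from Pd(PPh3)4 then inserts into the benzylic C–Br bond of 22, the alkenyl group passes from aluminium to palladium, and reductive elimination forms C1′–C2′ with retention of geometry. The closest known reaction type is the Negishi zirconium-catalysed methylalumination of terminal alkynes combined with palladium-catalysed coupling of alkenylalanes with benzylic halides. No ring closes and no stereocentre forms; the only stereo-element, the E olefin (methyl cis to C1′), follows from syn addition plus retention rather than from a selective olefination. The step needs metal at the terminal carbon, which the branched silyloxy-bearing C4′ enforces sterically, and reaction at the benzylic bromide only, which is secured because the electron-rich, doubly ortho-substituted aryl chloride is inert to Pd(PPh3)4 at rt. The water-accelerated, low-temperature carbometalation and removal of excess Me3Al before 22 is added should protect the dioxolane, the C4′ silyl ether and the ionisable benzylic bromide.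

Step 18
Reactants: 24 fully silylated coupling product
Product: 25 4-chloro-2-{(2E,4S)-4-hydroxy-3-methyl-5-[(6R,7S,8S)-6,7,8-trimethyl-1,4-dioxaspiro[4.5]decan-7-yl]pent-2-en-1-yl}-5-methylbenzene-1,3-diol
Conditions: Bu4NF, AcOH, THF, 0 °C → rt, degassed
Reagents that add atoms: none
Why: Fluoride-mediated cleavage of the two aryl and one alkyl silyl ethers; acetic acid buffering keeps the electron-rich resorcinol from base-promoted air oxidation and the ketal is unaffected.

Step 19
Reactants: 25 resorcinol ketal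
Product: 26 5-chloro-2-hydroxy-3-{(2E,4S)-4-hydroxy-3-methyl-5-[(6R,7S,8S)-6,7,8-trimethyl-1,4-dioxaspiro[4.5]decan-7-yl]pent-2-en-1-yl}-6-methylcyclohexa-2,5-diene-1,4-dione
Conditions: (KSO3)2NO, KH2PO4 buffer, acetone/H2O, rt
Reagents that add atoms: potassium nitrosodisulfonate (Fremy's salt), [K+].[K+].[O]N(S(=O)(=O)[O-])S(=O)(=O)[O-]
Why: Teuber oxidation with Fremy's salt, in which the nitroxyl radical oxygenates the only unsubstituted ring carbon, para to a hydroxyl group, to give the 2-hydroxy-1,4-benzoquinone; the alcohol, the olefin and the ketal are inert to this reagent.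

Step 20
Reactants: 26 hydroxyquinone ketal
Product: 27 5-chloro-2-hydroxy-3-{(2E,4S)-4-hydroxy-3-methyl-5-[(1S,2R,6S)-1,2,6-trimethyl-3-oxocyclohexyl]pent-2-en-1-yl}-6-methylcyclohexa-2,5-diene-1,4-dione (target)
Conditions: pyridinium p-toluenesulfonate (cat.), acetone/H2O, rt → 40 °C
Reagents that add atoms: water, O
Why: Mild acid-catalysed hydrolysis of the dioxolane, helped by relief of steric compression around the ketal, releases the ketone under conditions that should be too weak to enolise C2 of ring B or ionise the allylic alcohol.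

**Compound list**

1 | propanal | CCC=O | starting material
2 | but-3-en-2-one | CC(=O)C=C | starting material
3 | (2S)-2-methyl-5-oxohexanal | CC(=O)CC[C@H](C)C=O | intermediate
4 | (4S)-4-methylcyclohex-2-en-1-one | C[C@H]1CCC(=O)C=C1 | intermediate
5 | trimethyl{[(3R,4S)-4-methyl-3-(prop-2-en-1-yl)cyclohex-1-en-1-yl]oxy}silane | C=CC[C@H]1C=C(O[Si](C)(C)C)CC[C@@H]1C | intermediate
6 | (4S)-4-methyl-3-(prop-2-en-1-yl)cyclohex-2-en-1-one | C=CCC1=CC(=O)CC[C@@H]1C | intermediate
7 | lithium (3S,4S)-3,4-dimethyl-3-(prop-2-en-1-yl)cyclohex-1-en-1-olate | C=CC[C@@]1(C)[C@@H](C)CCC(O[Li])=C1 | intermediate (not isolated)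
8 | (2R,3S,4S)-2,3,4-trimethyl-3-(prop-2-en-1-yl)cyclohexan-1-one | C=CC[C@@]1(C)[C@@H](C)CCC(=O)[C@@H]1C | intermediate
9 | (6R,7S,8S)-6,7,8-trimethyl-7-(prop-2-en-1-yl)-1,4-dioxaspiro[4.5]decane | C=CC[C@@]1(C)[C@@H](C)CCC2(OCCO2)[C@@H]1C | intermediate
10 | 2-[(6R,7S,8S)-6,7,8-trimethyl-1,4-dioxaspiro[4.5]decan-7-yl]acetaldehyde | O=CC[C@@]1(C)[C@@H](C)CCC2(OCCO2)[C@@H]1C | intermediate
11 | ethynyltrimethylsilane | C#C[Si](C)(C)C | starting material
12 | lithium (trimethylsilyl)acetylide | [Li]C#C[Si](C)(C)C | intermediate (not isolated)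
13 | 4-(trimethylsilyl)-1-[(6R,7S,8S)-6,7,8-trimethyl-1,4-dioxaspiro[4.5]decan-7-yl]but-3-yn-2-ol, both carbinol epimers | C[Si](C)(C)C#CC(O)C[C@@]1(C)[C@@H](C)CCC2(OCCO2)[C@@H]1C | intermediate
14 | 4-(trimethylsilyl)-1-[(6R,7S,8S)-6,7,8-trimethyl-1,4-dioxaspiro[4.5]decan-7-yl]but-3-yn-2-one | C[Si](C)(C)C#CC(=O)C[C@@]1(C)[C@@H](C)CCC2(OCCO2)[C@@H]1C | intermediate
15 | (2S)-4-(trimethylsilyl)-1-[(6R,7S,8S)-6,7,8-trimethyl-1,4-dioxaspiro[4.5]decan-7-yl]but-3-yn-2-ol | C[Si](C)(C)C#C[C@@H](O)C[C@@]1(C)[C@@H](C)CCC2(OCCO2)[C@@H]1C | intermediate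
16 | (2S)-1-[(6R,7S,8S)-6,7,8-trimethyl-1,4-dioxaspiro[4.5]decan-7-yl]but-3-yn-2-ol | C#C[C@@H](O)C[C@@]1(C)[C@@H](C)CCC2(OCCO2)[C@@H]1C | intermediate
17 | tert-butyl(dimethyl){[(2S)-1-[(6R,7S,8S)-6,7,8-trimethyl-1,4-dioxaspiro[4.5]decan-7-yl]but-3-yn-2-yl]oxy}silane | C#C[C@@H](O[Si](C)(C)C(C)(C)C)C[C@@]1(C)[C@@H](C)CCC2(OCCO2)[C@@H]1C | intermediate (key-step precursor)
18 | 2,6-dihydroxy-4-methylbenzaldehyde | Cc1cc(O)c(C=O)c(O)c1 | starting material
19 | 3-chloro-2,6-dihydroxy-4-methylbenzaldehyde | Cc1cc(O)c(C=O)c(O)c1Cl | intermediate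
20 | 2,6-bis[(tert-butyldimethylsilyl)oxy]-3-chloro-4-methylbenzaldehyde | Cc1cc(O[Si](C)(C)C(C)(C)C)c(C=O)c(O[Si](C)(C)C(C)(C)C)c1Cl | intermediate
21 | {2,6-bis[(tert-butyldimethylsilyl)oxy]-3-chloro-4-methylphenyl}methanol | Cc1cc(O[Si](C)(C)C(C)(C)C)c(CO)c(O[Si](C)(C)C(C)(C)C)c1Cl | intermediate
22 | 2-(bromomethyl)-1,3-bis[(tert-butyldimethylsilyl)oxy]-4-chloro-5-methylbenzene | Cc1cc(O[Si](C)(C)C(C)(C)C)c(CBr)c(O[Si](C)(C)C(C)(C)C)c1Cl | intermediate (key-step precursor)
23 | [(1E,3S)-3-[(tert-butyldimethylsilyl)oxy]-2-methyl-4-[(6R,7S,8S)-6,7,8-trimethyl-1,4-dioxaspiro[4.5]decan-7-yl]but-1-en-1-yl]dimethylalane | C[Al](C)/C=C(\C)[C@@H](O[Si](C)(C)C(C)(C)C)C[C@@]1(C)[C@@H](C)CCC2(OCCO2)[C@@H]1C | intermediate (not isolated)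
24 | 2-{(2E,4S)-4-[(tert-butyldimethylsilyl)oxy]-3-methyl-5-[(6R,7S,8S)-6,7,8-trimethyl-1,4-dioxaspiro[4.5]decan-7-yl]pent-2-en-1-yl}-1,3-bis[(tert-butyldimethylsilyl)oxy]-4-chloro-5-methylbenzene | Cc1cc(O[Si](C)(C)C(C)(C)C)c(C/C=C(\C)[C@@H](O[Si](C)(C)C(C)(C)C)C[C@@]2(C)[C@@H](C)CCC3(OCCO3)[C@@H]2C)c(O[Si](C)(C)C(C)(C)C)c1Cl | intermediate (key-step product)
25 | 4-chloro-2-{(2E,4S)-4-hydroxy-3-methyl-5-[(6R,7S,8S)-6,7,8-trimethyl-1,4-dioxaspiro[4.5]decan-7-yl]pent-2-en-1-yl}-5-methylbenzene-1,3-diol | Cc1cc(O)c(C/C=C(\C)[C@@H](O)C[C@@]2(C)[C@@H](C)CCC3(OCCO3)[C@@H]2C)c(O)c1Cl | intermediate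
26 | 5-chloro-2-hydroxy-3-{(2E,4S)-4-hydroxy-3-methyl-5-[(6R,7S,8S)-6,7,8-trimethyl-1,4-dioxaspiro[4.5]decan-7-yl]pent-2-en-1-yl}-6-methylcyclohexa-2,5-diene-1,4-dione | CC1=C(Cl)C(=O)C(C/C=C(\C)[C@@H](O)C[C@@]2(C)[C@@H](C)CCC3(OCCO3)[C@@H]2C)=C(O)C1=O | intermediate
27 | 5-chloro-2-hydroxy-3-{(2E,4S)-4-hydroxy-3-methyl-5-[(1S,2R,6S)-1,2,6-trimethyl-3-oxocyclohexyl]pent-2-en-1-yl}-6-methylcyclohexa-2,5-diene-1,4-dione | CC1=C(Cl)C(=O)C(C/C=C(\C)[C@@H](O)C[C@@]2(C)[C@@H](C)CCC(=O)[C@@H]2C)=C(O)C1=O | target

**Count**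

Total steps: 20. Longest linear sequence: 16 (steps 1–12 and 17–20); the arene branch is steps 13–16.

**Steps most likely to fail**

1. Step 17. Aluminium Lewis acids left after the carbometalation may ionise the electron-rich benzylic bromide (self-alkylation, methyl transfer) or attack the dioxolane before the alkenyl group reaches palladium, so that the alane is consumed unproductively. The fallback reverses the polarity of the C1′–C2′ coupling. Setting out from 17, the same methylalumination is quenched with iodine to give the (E)-alkenyl iodide F1, which is purified free of aluminium. Setting out from 22, zinc insertion (Zn dust, LiCl, THF) gives the benzylzinc bromide F2. Negishi coupling of F1 with F2 (PdCl2(dppf), THF, rt) comes back to the route at 24.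

2. Step 5. C-Methylation of the hindered enolate beside the new quaternary centre may be slow, allowing proton transfer and over-alkylation, or may lack facial selectivity at C2. The fallback sets out from 6: the cuprate addition is run with Me3SiCl and the silyl enol ether F3 is isolated. Cyclopropanation with Et2Zn and CH2I2 (Furukawa variant of the Simmons–Smith reaction) should occur on the electron-rich enol ether, on the face away from the allyl group, and give the siloxycyclopropane F4. Acid-catalysed ring opening (TsOH, MeOH/CH2Cl2, 0 °C) cleaves the bond between the oxygenated carbon and the methylene, which becomes the C2 methyl with its configuration fixed by the cyclopropanation. This comes back to the route at 8.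

3. Step 20. Under the aqueous acid the hydroxyquinone may degrade (addition of its enolic OH to the C2′=C3′ olefin, ionisation at the allylic C4′), or C2 of ring B may epimerise through the enol before the hindered ketal is gone; the required C2 configuration is not clearly the more stable one. The fallback changes the order so that the quinone never meets acid. Setting out from 25, the dioxolane is hydrolysed on the more robust resorcinol (pyridinium p-toluenesulfonate, acetone/H2O, rt) to the resorcinol ketone F5. The Fremy's salt oxidation is then carried out last and comes back to the route at 27.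

**Further compounds**

F1 | step 17 | tert-butyl{[(1E,3S)-1-iodo-2-methyl-4-[(6R,7S,8S)-6,7,8-trimethyl-1,4-dioxaspiro[4.5]decan-7-yl]but-1-en-3-yl]oxy}dimethylsilane | I/C=C(\C)[C@@H](O[Si](C)(C)C(C)(C)C)C[C@@]1(C)[C@@H](C)CCC2(OCCO2)[C@@H]1C
F2 | step 17 | {2,6-bis[(tert-butyldimethylsilyl)oxy]-3-chloro-4-methylbenzyl}zinc bromide | Cc1cc(O[Si](C)(C)C(C)(C)C)c(C[Zn]Br)c(O[Si](C)(C)C(C)(C)C)c1Cl
F3 | step 5 | trimethyl{[(3S,4S)-3,4-dimethyl-3-(prop-2-en-1-yl)cyclohex-1-en-1-yl]oxy}silane | C=CC[C@@]1(C)[C@@H](C)CCC(O[Si](C)(C)C)=C1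
F4 | step 5 | trimethyl{[4,5-dimethyl-5-(prop-2-en-1-yl)bicyclo[4.1.0]heptan-1-yl]oxy}silane, cyclopropane methylene on the face opposite the allyl group | C=CC[C@@]1(C)[C@@H](C)CC[C@]2(O[Si](C)(C)C)C[C@H]12
F5 | step 20 | (2R,3S,4S)-3-[(2S,3E)-5-(3-chloro-2,6-dihydroxy-4-methylphenyl)-2-hydroxy-3-methylpent-3-en-1-yl]-2,3,4-trimethylcyclohexan-1-one | Cc1cc(O)c(C/C=C(\C)[C@@H](O)C[C@@]2(C)[C@@H](C)CCC(=O)[C@@H]2C)c(O)c1Cl
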